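**Strategy.** The seven-membered ring is cut at C5–C6 (the later enone C=C) and at the ring-fusion bond C3a–C8a (azulene locants). This exploits the 1,4-disposed oxygens on C4 and C7 of the seven-membered ring and the tertiary alcohol at C3 beside C3a. C5–C4–C3a becomes a silyloxyallyl cation unmasked from an enantioenriched α,β-epoxy enol silane, whose epoxide oxygen ends as the C3 hydroxyl. C6–C7–C8–C8a is a tethered 2-silyloxydiene. One silyl-triflate-triggered intramolecular (4+3) cycloaddition of the open-chain precursor closes both rings and sets C3a and C8a. Directed reduction, acylation and dehydrogenation finish the target.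

Key step: step 9

Remark on the chemistry: C6 (the methyl-bearing ring carbon) of 12–16 is an inconsequential epimer mixture (sp2 again after step 12) and carries no descriptor; bicyclic compounds are named with the azulene locants of the target; 1, 3, 8 and 15 are taken as commercial.

Step 1
Reactants: 1 hexa-1,5-diyne
Product: 2 (1E)-1-iodo-2-methylhex-1-en-5-yne
Conditions: AlMe3 (1 equiv), Cp2ZrCl2 (0.2 equiv), CH2Cl2, 0 °C to rt, 1 in threefold excess; then I2, THF, −30 °C
Reagents that add atoms: trimethylaluminium C[Al](C)C; iodine II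
Why: Negishi carboalumination (Cp2ZrCl2-catalysed syn addition of Me–Al across one terminal alkyne, Me to the internal carbon) followed by iodinolysis with retention should give the E iodoalkene, the excess of 1 limiting double addition.

Step 2
Reactants: 2 (1E)-1-iodo-2-methylhex-1-en-5-yne; 3 N-methoxy-N-methylacetamide
Product: 4 (7E)-8-iodo-7-methyloct-7-en-3-yn-2-one
Conditions: EtMgBr, THF, 0 to 40 °C; then 3, 0 °C; aq. NH4Cl
Reagents that add atoms: none
Why: Acylation of the alkynyl Grignard reagent with a Weinreb amide stops at the ynone through the chelated tetrahedral intermediate, and the iodoalkene does not exchange with EtMgBr.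

Step 3
Reactants: 4 (7E)-8-iodo-7-methyloct-7-en-3-yn-2-one
Product: 5 (3E,7E)-8-iodo-7-methyl-4-(propan-2-yl)octa-3,7-dien-2-one
Conditions: i-PrMgCl, CuBr·SMe2 (1.1 equiv each), THF, −78 °C; aq. NH4Cl
Reagents that add atoms: isopropylmagnesium chloride CC(C)[Mg]Cl
Why: Organocopper conjugate addition (syn carbocupration of the ynone, then protonation) should place isopropyl trans to acetyl, which is also the thermodynamically preferred geometry, so the 3E enone is expected, the iodoalkene being inert at −78 °C.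

Step 4
Reactants: 5 (3E,7E)-8-iodo-7-methyl-4-(propan-2-yl)octa-3,7-dien-2-one
Product: 6 (3E,7E)-8-iodo-7-methyl-4-(propan-2-yl)octa-3,7-dien-2-ol (racemic)
Conditions: NaBH4, CeCl3·7H2O, MeOH, −40 °C
Reagents that add atoms: none
Why: Luche reduction should give clean 1,2-reduction of the enone; the racemic carbinol centre is erased in step 7.

Step 5
Reactants: 6 (3E,7E)-8-iodo-7-methyl-4-(propan-2-yl)octa-3,7-dien-2-ol
Product: 7 (1RS)-1-[(2R,3R)-3-[(3E)-4-iodo-3-methylbut-3-en-1-yl]-3-(propan-2-yl)oxiran-2-yl]ethan-1-ol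
Conditions: D-fructose-derived Shi ketone (1,2:4,5-di-O-isopropylidene-D-erythro-2,3-hexodiulo-2,6-pyranose, 0.3 equiv), KHSO5 (Oxone grade), K2CO3, n-Bu4NHSO4, MeCN/dimethoxymethane–aq. Na2B4O7 (pH 10.5), 0 °C
Reagents that add atoms: potassium peroxymonosulfate [K+].[O-]S(=O)(=O)OO
Why: Shi epoxidation: the fructose-derived dioxirane should transfer oxygen stereospecifically to the electron-rich trisubstituted E alkene through the spiro transition state, on the face that sets both epoxide centres as 2R,3R (the sense known for E and trisubstituted alkenes with this ketone), while the iodoalkene is deactivated towards the electrophilic oxidant.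

Step 6
Reactants: 7 (1RS)-1-[(2R,3R)-3-[(3E)-4-iodo-3-methylbut-3-en-1-yl]-3-(propan-2-yl)oxiran-2-yl]ethan-1-ol; 8 propanal
Product: 9 (4E)-7-[(2R,3R)-3-(1-hydroxyethyl)-2-(propan-2-yl)oxiran-2-yl]-5-methylhept-4-en-3-ol (carbinol diastereomers)
Conditions: CrCl2 (4 equiv), NiCl2 (2 mol %), DMSO, rt
Reagents that add atoms: none
Why: Nozaki–Hiyama–Kishi coupling: nickel-catalysed oxidative addition and transfer to chromium should give an alkenylchromium species that adds to the aldehyde with retention of the E geometry and tolerates the free hydroxyl and the epoxide; the new carbinol centre is erased in step 7.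

Step 7
Reactants: 9 (4E)-7-[(2R,3R)-3-(1-hydroxyethyl)-2-(propan-2-yl)oxiran-2-yl]-5-methylhept-4-en-3-ol
Product: 10 (4E)-7-[(2R,3S)-3-acetyl-2-(propan-2-yl)oxiran-2-yl]-5-methylhept-4-en-3-one
Conditions: Dess–Martin periodinane (3 equiv), NaHCO3, CH2Cl2, 0 °C to rt
Reagents that add atoms: none
Why: Dess–Martin oxidation of both secondary alcohols should converge all diastereomers to one epoxy diketone, the buffered neutral conditions sparing the epoxy ketone.

Step 8
Reactants: 10 (4E)-7-[(2R,3S)-3-acetyl-2-(propan-2-yl)oxiran-2-yl]-5-methylhept-4-en-3-one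
Product: 11 (2R,3S)-2-[(3E,5Z)-3-methyl-5-[(triethylsilyl)oxy]hepta-3,5-dien-1-yl]-2-(propan-2-yl)-3-{1-[(triethylsilyl)oxy]ethenyl}oxirane
Conditions: Et3SiCl (3 equiv), then KN(SiMe3)2 (2.4 equiv), THF, −78 °C; Et3N quench, filtration through Et3N-deactivated silica
Reagents that add atoms: chlorotriethylsilane CC[Si](Cl)(CC)CC
Why: Kinetic deprotonation removes a methyl proton of the epoxy ketone and an α′ proton of the ethyl enone, and O-silylation should give the epoxy enol silane and the cross-conjugated 2-silyloxydiene, the potassium enolate favouring the Z enol ether (CH3 outside on the diene).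

Step 9
Reactants: 11 (2R,3S)-2-[(3E,5Z)-3-methyl-5-[(triethylsilyl)oxy]hepta-3,5-dien-1-yl]-2-(propan-2-yl)-3-{1-[(triethylsilyl)oxy]ethenyl}oxirane
Product: 13 (3R,3aR,8aR)-3-hydroxy-6,8a-dimethyl-3-(propan-2-yl)octahydroazulene-4,7-dione, via bis-silyl cycloadduct 12 (not isolated)
Conditions: Et3SiOTf (10 mol %), CH2Cl2, −78 °C; then HF·pyridine, THF, 0 °C
Reagents that add atoms: none
Why: Et3SiOTf silylates the epoxide oxygen and, assisted by the adjacent enol silane, C3a–O ionises towards a 2-silyloxyallyl cation (C5–C4–C3a) that the tethered 2-silyloxydiene (C6=C7–C8=C8a) captures in a (4+3) cycloaddition, the closest known reaction type being the silyl-triflate-catalysed intramolecular (4+3) cycloaddition of epoxy enol silanes with tethered dienes. The five-membered ring closes by attack of C8a on the epoxide carbon C3a in the endo mode with respect to the epoxide (both epoxide carbons end in the ring), and the seven-membered ring closes by the bond C5–C6 between the enol silane carbon and the diene terminus, suprafacially on both π components. C3a is controlled by the epoxide, whose C–O bond is displaced with inversion in an SN2-like event, so the epoxide from the E enone (acetyl-derived carbon cis to the tether) gives C4 cis to the C3 oxygen, while C3 itself is carried over unchanged. C8a is controlled by the transition-state geometry: with the tether outside on both partners (W-shaped cation enforced by A(1,3) strain, E diene), the extended arrangement that keeps the two silyloxy groups apart should lead to the trans ring fusion, and C6 forms without consequence. The step needs (4+3) closure over (3+2) closure and over semipinacol or elimination paths of the trisubstituted epoxide; the trans-disposed arms disfavour five-ring closure at C8, and low temperature with catalytic silyl triflate favours direct capture. HF·pyridine added to the same flask then cleaves both silyl groups to the hydroxy diketone.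

Step 10
Reactants: 13 (3R,3aR,8aR)-3-hydroxy-6,8a-dimethyl-3-(propan-2-yl)octahydroazulene-4,7-dione
Product: 14 (3R,3aS,4S,8aR)-3,4-dihydroxy-6,8a-dimethyl-3-(propan-2-yl)octahydroazulen-7(1H)-one
Conditions: Me4NBH(OAc)3, MeCN/AcOH (1:1), −30 to −20 °C
Reagents that add atoms: none
Why: Evans–Saksena reduction: the C3 hydroxyl exchanges onto boron and delivers hydride intramolecularly to the C4 carbonyl face on its own side (the face beside C8a that external hydride would avoid), which should give the 4S alcohol anti to the C3 hydroxyl, while the C7 ketone has no directing hydroxyl and stays.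

Step 11
Reactants: 14 (3R,3aS,4S,8aR)-3,4-dihydroxy-6,8a-dimethyl-3-(propan-2-yl)octahydroazulen-7(1H)-one; 15 (2E)-3-[4-(acetyloxy)phenyl]prop-2-enoic acid
Product: 16 (3R,3aS,4S,8aR)-3-hydroxy-6,8a-dimethyl-7-oxo-3-(propan-2-yl)decahydroazulen-4-yl (2E)-3-[4-(acetyloxy)phenyl]prop-2-enoate
Conditions: EDC·HCl (1-ethyl-3-(3-dimethylaminopropyl)carbodiimide hydrochloride), DMAP (0.1 equiv), CH2Cl2, 0 °C to rt
Reagents that add atoms: none
Why: Steglich esterification should acylate only the secondary C4 hydroxyl, the tertiary C3 hydroxyl being inert.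

Step 12
Reactants: 16 (3R,3aS,4S,8aR)-3-hydroxy-6,8a-dimethyl-7-oxo-3-(propan-2-yl)decahydroazulen-4-yl (2E)-3-[4-(acetyloxy)phenyl]prop-2-enoate
Product: 17 (3R,3aS,4S,8aR)-3-hydroxy-6,8a-dimethyl-7-oxo-3-(propan-2-yl)-1,2,3,3a,4,7,8,8a-octahydroazulen-4-yl (2E)-3-[4-(acetyloxy)phenyl]prop-2-enoate
Conditions: IBX (2.5 equiv), DMSO, 70 °C
Reagents that add atoms: none
Why: IBX dehydrogenation of the C7 ketone can only run towards C6/C5, because C8 is flanked by the quaternary C8a (no β-hydrogen), so the conjugated trisubstituted enone should form and the C6 epimer mixture is erased.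

Step 13
Reactants: 17 (3R,3aS,4S,8aR)-3-hydroxy-6,8a-dimethyl-7-oxo-3-(propan-2-yl)-1,2,3,3a,4,7,8,8a-octahydroazulen-4-yl (2E)-3-[4-(acetyloxy)phenyl]prop-2-enoate
Product: 18 (3R,3aS,4S,8aR)-3-hydroxy-6,8a-dimethyl-7-oxo-3-(propan-2-yl)-1,2,3,3a,4,7,8,8a-octahydroazulen-4-yl (2E)-3-(4-hydroxyphenyl)prop-2-enoate
Conditions: K2CO3 (0.2 equiv), MeOH, 0 °C
Reagents that add atoms: none
Why: Mild base-catalysed methanolysis (transesterification) should cleave the aryl acetate much faster than the hindered cinnamate ester, releasing the phenol and giving the target.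

**Compound list**

1 | hexa-1,5-diyne | C#CCCC#C | starting material
2 | (1E)-1-iodo-2-methylhex-1-en-5-yne | C#CCC/C(C)=C/I | intermediate
3 | N-methoxy-N-methylacetamide | CC(=O)N(C)OC | starting material
4 | (7E)-8-iodo-7-methyloct-7-en-3-yn-2-one | CC(=O)C#CCC/C(C)=C/I | intermediate
5 | (3E,7E)-8-iodo-7-methyl-4-(propan-2-yl)octa-3,7-dien-2-one | CC(=O)/C=C(\CC/C(C)=C/I)C(C)C | intermediate
6 | (3E,7E)-8-iodo-7-methyl-4-(propan-2-yl)octa-3,7-dien-2-ol (racemic) | CC(O)/C=C(\CC/C(C)=C/I)C(C)C | intermediate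
7 | (1RS)-1-[(2R,3R)-3-[(3E)-4-iodo-3-methylbut-3-en-1-yl]-3-(propan-2-yl)oxiran-2-yl]ethan-1-ol | CC(O)[C@H]1O[C@@]1(C(C)C)CC/C(C)=C/I | intermediate
8 | propanal | CCC=O | starting material
9 | (4E)-7-[(2R,3R)-3-(1-hydroxyethyl)-2-(propan-2-yl)oxiran-2-yl]-5-methylhept-4-en-3-ol (carbinol diastereomers) | CC(O)[C@H]1O[C@@]1(C(C)C)CC/C(C)=C/C(O)CC | intermediate
10 | (4E)-7-[(2R,3S)-3-acetyl-2-(propan-2-yl)oxiran-2-yl]-5-methylhept-4-en-3-one | CC(=O)[C@H]1O[C@@]1(C(C)C)CC/C(C)=C/C(=O)CC | intermediate
11 | (2R,3S)-2-[(3E,5Z)-3-methyl-5-[(triethylsilyl)oxy]hepta-3,5-dien-1-yl]-2-(propan-2-yl)-3-{1-[(triethylsilyl)oxy]ethenyl}oxirane | C=C(O[Si](CC)(CC)CC)[C@H]1O[C@@]1(C(C)C)CC/C(C)=C/C(O[Si](CC)(CC)CC)=C/C | intermediate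
12 | (3R,3aR,8aR)-6,8a-dimethyl-3-(propan-2-yl)-3,7-bis[(triethylsilyl)oxy]-2,3,3a,5,6,8a-hexahydroazulen-4(1H)-one (bis-silyl cycloadduct, not isolated) | CC1CC(=O)[C@@H]2[C@](C)(CC[C@@]2(O[Si](CC)(CC)CC)C(C)C)C=C1O[Si](CC)(CC)CC | intermediate
13 | (3R,3aR,8aR)-3-hydroxy-6,8a-dimethyl-3-(propan-2-yl)octahydroazulene-4,7-dione | CC1CC(=O)[C@@H]2[C@](C)(CC[C@@]2(O)C(C)C)CC1=O | intermediate
14 | (3R,3aS,4S,8aR)-3,4-dihydroxy-6,8a-dimethyl-3-(propan-2-yl)octahydroazulen-7(1H)-one | CC1C[C@H](O)[C@@H]2[C@](C)(CC[C@@]2(O)C(C)C)CC1=O | intermediate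
15 | (2E)-3-[4-(acetyloxy)phenyl]prop-2-enoic acid | CC(=O)Oc1ccc(/C=C/C(=O)O)cc1 | starting material
16 | (3R,3aS,4S,8aR)-3-hydroxy-6,8a-dimethyl-7-oxo-3-(propan-2-yl)decahydroazulen-4-yl (2E)-3-[4-(acetyloxy)phenyl]prop-2-enoate | CC1C[C@H](OC(=O)/C=C/c2ccc(OC(C)=O)cc2)[C@@H]2[C@](C)(CC[C@@]2(O)C(C)C)CC1=O | intermediate
17 | (3R,3aS,4S,8aR)-3-hydroxy-6,8a-dimethyl-7-oxo-3-(propan-2-yl)-1,2,3,3a,4,7,8,8a-octahydroazulen-4-yl (2E)-3-[4-(acetyloxy)phenyl]prop-2-enoate | CC1=C[C@H](OC(=O)/C=C/c2ccc(OC(C)=O)cc2)[C@@H]2[C@](C)(CC[C@@]2(O)C(C)C)CC1=O | intermediate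
18 | (3R,3aS,4S,8aR)-3-hydroxy-6,8a-dimethyl-7-oxo-3-(propan-2-yl)-1,2,3,3a,4,7,8,8a-octahydroazulen-4-yl (2E)-3-(4-hydroxyphenyl)prop-2-enoate | CC1=C[C@H](OC(=O)/C=C/c2ccc(O)cc2)[C@@H]2[C@](C)(CC[C@@]2(O)C(C)C)CC1=O | target

Total step count: 13. Longest linear sequence: 13 steps (from 1).

**Steps most likely to fail**

1. Step 9. The fully substituted epoxide carbon may ionise instead (hydride or alkyl shift, elimination). The enol silane carbon may close onto C8 (five-ring, (3+2) mode). Passage through the compact arrangement would erode the trans ring fusion. Fallback, setting out from 10 and coming back at 13: the two bonds are made one after the other.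
   - SmI2 (THF/MeOH, −90 °C) cleaves the Cα–O bond of the epoxy ketone to the open-chain hydroxy diketone F1.
   - Et3SiOTf/2,6-lutidine gives the tertiary silyl ether F2, which blocks retro-aldol cleavage.
   - KOt-Bu (cat.) in THF/t-BuOH closes the five-membered ring by reversible 5-exo-trig Michael addition of the internal methyl-ketone enolate to the enone. The acetyl-bearing carbon should settle trans to isopropyl and to the CH2 arm, giving the cyclopentane diketone F3.
   - LiN(i-Pr)2 (2.2 equiv, −78 °C) then Cu(OTf)2 joins the acetyl CH3 and ethyl CH2 carbons by intramolecular oxidative enolate coupling, giving the bicyclic silyl ether F4.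
   - HF·pyridine returns 13.

2. Step 5. Facial selectivity may erode on the racemic secondary allylic alcohol, and the oxidant may attack at iodine. Fallback, setting out from 2 and coming back at 7: the epoxide is set on a primary allylic alcohol.
   - EtMgBr then ClCO2Me gives the methyl ynoate F5.
   - i-PrMgCl/CuBr·SMe2 (−78 °C, syn addition) gives the E enoate F6.
   - i-Bu2AlH (CH2Cl2, −78 °C) gives the primary allylic alcohol F7.
   - Sharpless asymmetric epoxidation (Ti(OiPr)4, D-(−)-diisopropyl tartrate, t-BuOOH, 4 Å sieves, CH2Cl2, −20 °C) gives the epoxy alcohol F8.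
   - Dess–Martin oxidation gives the epoxy aldehyde F9.
   - MeMgBr (THF, −78 °C) returns 7.

3. Step 12. Desaturation may run towards the methyl group (exocyclic methylene), or heat may cause loss of the allylic acyloxy group and over-oxidation. Fallback, setting out from 16 and coming back at 17: a two-stage selenoxide elimination.
   - Acid-catalysed selenenylation with PhSeCl (EtOAc, cat. HCl, rt) at the more substituted α-carbon C6 gives the α-phenylselanyl ketone F10.
   - H2O2/pyridine (CH2Cl2, 0 °C) oxidises selenium, and syn-elimination towards the ring hydrogen at C5 gives 17.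

**Further compounds**

F1 | step 9 | (4S,7E)-4-hydroxy-7-methyl-4-(propan-2-yl)undec-7-ene-2,9-dione | CC(=O)C[C@](O)(C(C)C)CC/C(C)=C/C(=O)CC
F2 | step 9 | (4S,7E)-7-methyl-4-(propan-2-yl)-4-[(triethylsilyl)oxy]undec-7-ene-2,9-dione | CC(=O)C[C@](O[Si](CC)(CC)CC)(C(C)C)CC/C(C)=C/C(=O)CC
F3 | step 9 | 1-[(1R,2R,3R)-2-acetyl-1-methyl-3-(propan-2-yl)-3-[(triethylsilyl)oxy]cyclopentyl]butan-2-one | CC(=O)[C@@H]1[C@](C)(CC[C@@]1(O[Si](CC)(CC)CC)C(C)C)CC(=O)CC
F4 | step 9 | (3R,3aR,8aR)-6,8a-dimethyl-3-(propan-2-yl)-3-[(triethylsilyl)oxy]octahydroazulene-4,7-dione | CC1CC(=O)[C@@H]2[C@](C)(CC[C@@]2(O[Si](CC)(CC)CC)C(C)C)CC1=O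
F5 | step 5 | methyl (6E)-7-iodo-6-methylhept-6-en-2-ynoate | COC(=O)C#CCC/C(C)=C/I
F6 | step 5 | methyl (2E,6E)-7-iodo-6-methyl-3-(propan-2-yl)hepta-2,6-dienoate | COC(=O)/C=C(\CC/C(C)=C/I)C(C)C
F7 | step 5 | (2E,6E)-7-iodo-6-methyl-3-(propan-2-yl)hepta-2,6-dien-1-ol | OC/C=C(\CC/C(C)=C/I)C(C)C
F8 | step 5 | [(2R,3R)-3-[(3E)-4-iodo-3-methylbut-3-en-1-yl]-3-(propan-2-yl)oxiran-2-yl]methanol | OC[C@H]1O[C@@]1(C(C)C)CC/C(C)=C/I
F9 | step 5 | (2S,3R)-3-[(3E)-4-iodo-3-methylbut-3-en-1-yl]-3-(propan-2-yl)oxirane-2-carbaldehyde | O=C[C@H]1O[C@@]1(C(C)C)CC/C(C)=C/I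
F10 | step 12 | (3R,3aS,4S,8aR)-3-hydroxy-6,8a-dimethyl-7-oxo-6-(phenylselanyl)-3-(propan-2-yl)decahydroazulen-4-yl (2E)-3-[4-(acetyloxy)phenyl]prop-2-enoate | CC1([Se]c3ccccc3)C[C@H](OC(=O)/C=C/c2ccc(OC(C)=O)cc2)[C@@H]2[C@](C)(CC[C@@]2(O)C(C)C)CC1=O
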